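**Retrosynthetic overview**
1. Target 23 ⇐ tricyclic alcohol 18: angeloylation of the 9α-OH, then acylative opening of a C-6/C-15 tetrahydrofuran (gives 6β-OAc with retention) and oxidation of the freed C-15 halide to the enal.
2. 18 ⇐ keto acid 15: α-bromination and intramolecular carboxylate SN2 (inversion) close the cis lactone; Luche reduction sets C-9.
3. 15 ⇐ enone 11 by a new palladium domino carbopalladation/enolate vinylation that forms C-4–C-5, the tetrahydrofuran ring and the C-10 quaternary centre.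
4. 11 ⇐ (S)-carvone: α'-hydroxylation, O-(2-bromoallyl)ation, Wharton carbonyl transposition, ene chlorination/oxidation of the isopropenyl group.
5. Ring order: carbocycle from the chiral pool, then the tetrahydrofuran ring (step 9), then the lactone ring (step 12); the tetrahydrofuran ring is opened again in step 15.

Assumption: the SMILES is taken as the absolute configuration; locants C-1 to C-15 are elemane locants (ring C-5 to C-10; C-1/C-2 vinyl and C-14 methyl on C-10; C-3/C-4/C-15 on C-5; C-11/C-12/C-13 on C-7), and β is the ring face carrying the C-14 methyl.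

**Route**

Step 1
Reactants: 1 (S)-(+)-carvone
Product: 2 (5R,6R)-6-hydroxy-2-methyl-5-(prop-1-en-2-yl)cyclohex-2-en-1-one
Conditions: KN(SiMe3)2, THF, −78 °C; 3-phenyl-2-(phenylsulfonyl)oxaziridine, −78 °C; AcOH
Reagents that add atoms: 3-phenyl-2-(phenylsulfonyl)oxaziridine, O=S(=O)(N1OC1c1ccccc1)c1ccccc1
Why: Kinetic α'-deprotonation and Davis enolate hydroxylation deliver oxygen anti to the adjacent isopropenyl group, giving the trans α-ketol whose oxygen becomes the C-6 oxygen of the target.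

Step 2
Reactants: 2 (5R,6R)-6-hydroxy-2-methyl-5-(prop-1-en-2-yl)cyclohex-2-en-1-one; 3 2,3-dibromoprop-1-ene
Product: 4 (5R,6R)-6-[(2-bromoprop-2-en-1-yl)oxy]-2-methyl-5-(prop-1-en-2-yl)cyclohex-2-en-1-one
Conditions: Ag2O, 4 Å MS, CH2Cl2, rt, dark
Reagents that add atoms: none
Why: Silver-oxide-promoted Williamson (Purdie-type) O-alkylation at the allylic bromide end etherifies the α-ketol without strong base, so the carbinol centre is not epimerised and the vinylic bromide is kept for step 9.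

Step 3
Reactants: 4 (5R,6R)-6-[(2-bromoprop-2-en-1-yl)oxy]-2-methyl-5-(prop-1-en-2-yl)cyclohex-2-en-1-one
Product: 5 (1S,3R,4R,6S)-3-[(2-bromoprop-2-en-1-yl)oxy]-1-methyl-4-(prop-1-en-2-yl)-7-oxabicyclo[4.1.0]heptan-2-one
Conditions: 30% aq. H2O2, NaOH (cat.), MeOH, 0 °C
Reagents that add atoms: hydrogen peroxide, OO
Why: Weitz–Scheffer nucleophilic epoxidation of the enone occurs anti to the isopropenyl group as for carvone itself, and the two new centres are erased in steps 4 and 5.

Step 4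
Reactants: 5 (1S,3R,4R,6S)-3-[(2-bromoprop-2-en-1-yl)oxy]-1-methyl-4-(prop-1-en-2-yl)-7-oxabicyclo[4.1.0]heptan-2-one
Product: 7 (1S,4S,5R)-4-[(2-bromoprop-2-en-1-yl)oxy]-2-methyl-5-(prop-1-en-2-yl)cyclohex-2-en-1-ol, via epoxy hydrazone 6 (not isolated)
Conditions: N2H4·H2O, AcOH (cat.), MeOH, 0 °C to rt, under N2
Reagents that add atoms: hydrazine, NN (its nitrogens are in 6 only)
Why: Wharton transposition: the epoxy hydrazone fragments with loss of N2 to the transposed allylic alcohol, so the ether-bearing carbon becomes the γ-carbon of the future enone, and epoxide opening is much faster than Kishner-type loss of the alkoxy group.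

Step 5
Reactants: 7 (1S,4S,5R)-4-[(2-bromoprop-2-en-1-yl)oxy]-2-methyl-5-(prop-1-en-2-yl)cyclohex-2-en-1-ol
Product: 8 (4S,5R)-4-[(2-bromoprop-2-en-1-yl)oxy]-2-methyl-5-(prop-1-en-2-yl)cyclohex-2-en-1-one
Conditions: MnO2 (activated), CH2Cl2, rt
Reagents that add atoms: none
Why: Selective MnO2 oxidation of the allylic alcohol gives the transposed enone with the C-6 ether trans to the C-7 side chain untouched.

Step 6
Reactants: 8 (4S,5R)-4-[(2-bromoprop-2-en-1-yl)oxy]-2-methyl-5-(prop-1-en-2-yl)cyclohex-2-en-1-one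
Product: 9 (4S,5R)-4-[(2-bromoprop-2-en-1-yl)oxy]-5-(3-chloroprop-1-en-2-yl)-2-methylcyclohex-2-en-1-one
Conditions: Ca(OCl)2, CO2 (dry ice), CH2Cl2/H2O, 0 °C
Reagents that add atoms: calcium hypochlorite, [Ca+2].[O-]Cl.[O-]Cl
Why: Ene-type allylic chlorination by HOCl (as in carvone to 10-chlorocarvone) is selective for the electron-rich isopropenyl alkene over the enone and the bromo-substituted alkene.

Step 7
Reactants: 9 (4S,5R)-4-[(2-bromoprop-2-en-1-yl)oxy]-5-(3-chloroprop-1-en-2-yl)-2-methylcyclohex-2-en-1-one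
Product: 10 2-[(1R,2S)-2-[(2-bromoprop-2-en-1-yl)oxy]-4-methyl-5-oxocyclohex-3-en-1-yl]prop-2-enal
Conditions: N-methylmorpholine N-oxide, NaI (cat.), NaHCO3, MeCN, 50 °C
Reagents that add atoms: N-methylmorpholine N-oxide, C[N+]1([O-])CCOCC1
Why: Amine N-oxide oxidation of an allylic halide (Kornblum/Ganem type: O-alkylation of the N-oxide then elimination) gives the 2-substituted acrolein without touching a stereocentre.

Step 8
Reactants: 10 2-[(1R,2S)-2-[(2-bromoprop-2-en-1-yl)oxy]-4-methyl-5-oxocyclohex-3-en-1-yl]prop-2-enal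
Product: 11 (4S,5R)-4-[(2-bromoprop-2-en-1-yl)oxy]-5-(3,3-dimethoxyprop-1-en-2-yl)-2-methylcyclohex-2-en-1-one
Conditions: HC(OMe)3, pyridinium p-toluenesulfonate (cat.), MeOH, rt
Reagents that add atoms: trimethyl orthoformate, COC(OC)OC
Why: Acid-catalysed acetalisation masks the aldehyde (the conjugated ring ketone acetalises far more slowly), so no aldehyde or acrylate acceptor can trap the enolate formed in step 9.

Step 9
Reactants: 11 (4S,5R)-4-[(2-bromoprop-2-en-1-yl)oxy]-5-(3,3-dimethoxyprop-1-en-2-yl)-2-methylcyclohex-2-en-1-one; 12 tributyl(ethenyl)stannane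
Product: 13 (3aS,4S,7R,7aR)-7-(3,3-dimethoxyprop-1-en-2-yl)-4-ethenyl-4-methyl-3-methylidenehexahydro-1-benzofuran-5(2H)-one
Conditions: Pd2(dba)3 (5 mol %, dba = dibenzylideneacetone), P(2-furyl)3 (20 mol %), CuI (10 mol %), DMF, 70 °C
Reagents that add atoms: none
Why: Proposed new method: a domino 5-exo carbopalladation/enolate vinylation in which zerovalent palladium inserts into the alkenyl C–Br bond, the alkenylpalladium adds to the enone β-carbon on the face of the C-6–O tether (only cis ring fusion is possible, which sets C-5), and the resulting tertiary divalent-palladium enolate, which has no syn β-hydrogen on C-5 and equilibrates through its O-bound form, is intercepted by Stille transmetalation and reductively eliminates on the less hindered face anti to the new C-5–C-4 bond to give the C-10 quaternary centre with vinyl α; the closest known reactions are domino Heck cyclisation/Stille termination at neopentyl palladium intermediates, reductive Heck cyclisations of alkenyl halides onto enones and palladium-catalysed α-vinylation of ketone enolates.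

Step 10
Reactants: 13 (3aS,4S,7R,7aR)-7-(3,3-dimethoxyprop-1-en-2-yl)-4-ethenyl-4-methyl-3-methylidenehexahydro-1-benzofuran-5(2H)-one
Product: 14 2-[(3aS,4S,7R,7aR)-4-ethenyl-4-methyl-3-methylidene-5-oxooctahydro-1-benzofuran-7-yl]prop-2-enal
Conditions: pyridinium p-toluenesulfonate (cat.), acetone/H2O, 40 °C
Reagents that add atoms: water, O
Why: Mild acid-catalysed acetal hydrolysis returns the enal while the cyclic allyl ether, ketone and alkenes are stable.

Step 11
Reactants: 14 2-[(3aS,4S,7R,7aR)-4-ethenyl-4-methyl-3-methylidene-5-oxooctahydro-1-benzofuran-7-yl]prop-2-enal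
Product: 15 2-[(3aS,4S,7R,7aR)-4-ethenyl-4-methyl-3-methylidene-5-oxooctahydro-1-benzofuran-7-yl]prop-2-enoic acid
Conditions: NaClO2, NaH2PO4, 2-methyl-2-butene, t-BuOH/H2O, 0 °C to rt
Reagents that add atoms: sodium chlorite, [Na+].[O-]Cl=O
Why: Pinnick oxidation converts the enal into the acrylic acid chemoselectively, the scavenger removing HOCl so the other alkenes are not chlorinated.

Step 12
Reactants: 15 2-[(3aS,4S,7R,7aR)-4-ethenyl-4-methyl-3-methylidene-5-oxooctahydro-1-benzofuran-7-yl]prop-2-enoic acid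
Product: 17 (5αH,7βH,8βH)-6β,15-epoxy-9-oxoelema-1,3,11(13)-trien-12,8-olide, via bromo keto acid 16 (not isolated)
Conditions: LiN(SiMe3)2 (2.2 equiv), THF, −78 °C; N-bromosuccinimide, −78 °C; then rt; AcOH
Reagents that add atoms: N-bromosuccinimide, O=C1CCC(=O)N1Br (its bromine is in 16 only)
Why: The ketone can enolise only toward C-8 (C-10 is quaternary), enolate bromination occurs anti to the C-7 substituent (8β-Br), and the carboxylate then displaces bromide by intramolecular SN2 with inversion to give the cis-fused α-methylene-γ-lactone with the C-8 oxygen α.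

Step 13
Reactants: 17 (5αH,7βH,8βH)-6β,15-epoxy-9-oxoelema-1,3,11(13)-trien-12,8-olide
Product: 18 (5αH,7βH,8βH)-6β,15-epoxy-9α-hydroxyelema-1,3,11(13)-trien-12,8-olide
Conditions: NaBH4, CeCl3·7H2O, MeOH, −78 °C
Reagents that add atoms: none
Why: Luche 1,2-reduction (no conjugate reduction of the α-methylene lactone) in which hydride attacks from the β face, anti to the C-8–O bond and away from the α-face lactone ring (polar Felkin–Anh, convex-face attack), giving the 9α-alcohol cis to the lactone oxygen.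

Step 14
Reactants: 18 (5αH,7βH,8βH)-6β,15-epoxy-9α-hydroxyelema-1,3,11(13)-trien-12,8-olide; 19 (2Z)-2-methylbut-2-enoic acid
Product: 21 (5αH,7βH,8βH)-9α-[(2Z)-2-methylbut-2-enoyloxy]-6β,15-epoxyelema-1,3,11(13)-trien-12,8-olide, via mixed anhydride 20 (not isolated)
Conditions: 19, 2,4,6-trichlorobenzoyl chloride, Et3N, toluene, rt; then 18, toluene, 80 °C
Reagents that add atoms: 2,4,6-trichlorobenzoyl chloride, O=C(Cl)c1c(Cl)cc(Cl)cc1Cl (its atoms are in 20 only)
Why: Yamaguchi esterification through the mixed anhydride, run without a nucleophilic pyridine catalyst, acylates the hindered C-9 alcohol while keeping the Z (angelate) geometry and touching no stereocentre.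

Step 15
Reactants: 21 (5αH,7βH,8βH)-9α-[(2Z)-2-methylbut-2-enoyloxy]-6β,15-epoxyelema-1,3,11(13)-trien-12,8-olide
Product: 22 (3aR,4S,5R,6S,7S,7aR)-4-(acetyloxy)-6-ethenyl-5-(3-iodoprop-1-en-2-yl)-6-methyl-3-methylidene-2-oxooctahydro-1-benzofuran-7-yl (2Z)-2-methylbut-2-enoate
Conditions: AcCl, NaI, MeCN, 0 °C
Reagents that add atoms: acetyl chloride, CC(=O)Cl; sodium iodide, [Na+].[I-]
Why: Acylative ether cleavage: acetyl iodide O-acylates the ring oxygen and iodide attacks the allylic C-15 (SN2 or SN2', same product), so the C-6–O bond is never broken and the 6β-acetate forms with retention.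

Step 16
Reactants: 22 (3aR,4S,5R,6S,7S,7aR)-4-(acetyloxy)-6-ethenyl-5-(3-iodoprop-1-en-2-yl)-6-methyl-3-methylidene-2-oxooctahydro-1-benzofuran-7-yl (2Z)-2-methylbut-2-enoate
Product: 23 (3aR,4S,5R,6S,7S,7aR)-4-(acetyloxy)-6-ethenyl-6-methyl-3-methylidene-2-oxo-5-(3-oxoprop-1-en-2-yl)octahydro-1-benzofuran-7-yl (2Z)-2-methylbut-2-enoate
Conditions: N-methylmorpholine N-oxide, NaHCO3, 4 Å MS, MeCN, rt
Reagents that add atoms: N-methylmorpholine N-oxide, C[N+]1([O-])CCOCC1
Why: Amine N-oxide (Kornblum/Ganem-type) oxidation of the allylic iodide gives the 2-substituted acrolein under near-neutral conditions that the angelate, acetate and α-methylene lactone tolerate.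

**Compound list**

1 | (5S)-2-methyl-5-(prop-1-en-2-yl)cyclohex-2-en-1-one, (S)-(+)-carvone | CC1=CC[C@H](C(C)=C)CC1=O | starting material
2 | (5R,6R)-6-hydroxy-2-methyl-5-(prop-1-en-2-yl)cyclohex-2-en-1-one (trans) | CC1=CC[C@H](C(C)=C)[C@@H](O)C1=O | intermediate
3 | 2,3-dibromoprop-1-ene | BrCC(Br)=C | starting material
4 | (5R,6R)-6-[(2-bromoprop-2-en-1-yl)oxy]-2-methyl-5-(prop-1-en-2-yl)cyclohex-2-en-1-one | CC1=CC[C@H](C(C)=C)[C@@H](OCC(Br)=C)C1=O | intermediate
5 | (1S,3R,4R,6S)-3-[(2-bromoprop-2-en-1-yl)oxy]-1-methyl-4-(prop-1-en-2-yl)-7-oxabicyclo[4.1.0]heptan-2-one (epoxide anti to isopropenyl) | C[C@]12O[C@H]1C[C@H](C(C)=C)[C@@H](OCC(Br)=C)C2=O | intermediate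
6 | hydrazone of 5 (C=N–NH2 in place of C=O, other centres unchanged) | C[C@]12O[C@H]1C[C@H](C(C)=C)[C@@H](OCC(Br)=C)C2=NN | intermediate (not isolated)
7 | (1S,4S,5R)-4-[(2-bromoprop-2-en-1-yl)oxy]-2-methyl-5-(prop-1-en-2-yl)cyclohex-2-en-1-ol | CC=1[C@@H](O)C[C@H](C(C)=C)[C@@H](OCC(Br)=C)C=1 | intermediate
8 | (4S,5R)-4-[(2-bromoprop-2-en-1-yl)oxy]-2-methyl-5-(prop-1-en-2-yl)cyclohex-2-en-1-one | CC=1C(=O)C[C@H](C(C)=C)[C@@H](OCC(Br)=C)C=1 | intermediate
9 | (4S,5R)-4-[(2-bromoprop-2-en-1-yl)oxy]-5-(3-chloroprop-1-en-2-yl)-2-methylcyclohex-2-en-1-one | CC=1C(=O)C[C@H](C(CCl)=C)[C@@H](OCC(Br)=C)C=1 | intermediate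
10 | 2-[(1R,2S)-2-[(2-bromoprop-2-en-1-yl)oxy]-4-methyl-5-oxocyclohex-3-en-1-yl]prop-2-enal | CC=1C(=O)C[C@H](C(C=O)=C)[C@@H](OCC(Br)=C)C=1 | intermediate
11 | (4S,5R)-4-[(2-bromoprop-2-en-1-yl)oxy]-5-(3,3-dimethoxyprop-1-en-2-yl)-2-methylcyclohex-2-en-1-one | CC=1C(=O)C[C@H](C(=C)C(OC)OC)[C@@H](OCC(Br)=C)C=1 | intermediate
12 | tributyl(ethenyl)stannane | C=C[Sn](CCCC)(CCCC)CCCC | starting material
13 | (3aS,4S,7R,7aR)-7-(3,3-dimethoxyprop-1-en-2-yl)-4-ethenyl-4-methyl-3-methylidenehexahydro-1-benzofuran-5(2H)-one (cis-fused; C-10 methyl β, vinyl α) | C=C[C@]1(C)C(=O)C[C@H](C(=C)C(OC)OC)[C@H]2OCC(=C)[C@@H]12 | intermediate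
14 | 2-[(3aS,4S,7R,7aR)-4-ethenyl-4-methyl-3-methylidene-5-oxooctahydro-1-benzofuran-7-yl]prop-2-enal | C=C[C@]1(C)C(=O)C[C@H](C(=C)C=O)[C@H]2OCC(=C)[C@@H]12 | intermediate
15 | 2-[(3aS,4S,7R,7aR)-4-ethenyl-4-methyl-3-methylidene-5-oxooctahydro-1-benzofuran-7-yl]prop-2-enoic acid | C=C[C@]1(C)C(=O)C[C@H](C(=C)C(=O)O)[C@H]2OCC(=C)[C@@H]12 | intermediate
16 | 2-[(3aS,4S,6S,7R,7aS)-6-bromo-4-ethenyl-4-methyl-3-methylidene-5-oxooctahydro-1-benzofuran-7-yl]prop-2-enoic acid (8β-bromide, trans to the side chain) | C=C[C@]1(C)C(=O)[C@@H](Br)[C@H](C(=C)C(=O)O)[C@H]2OCC(=C)[C@@H]12 | intermediate (not isolated)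
17 | (5αH,7βH,8βH)-6β,15-epoxy-9-oxoelema-1,3,11(13)-trien-12,8-olide (cis α-methylene-γ-lactone on the α face at C-7/C-8; cis 3-methylidene tetrahydrofuran on the β face at C-5/C-6) | C=C[C@]1(C)C(=O)[C@@H]2OC(=O)C(=C)[C@@H]2[C@H]3OCC(=C)[C@@H]13 | intermediate
18 | (5αH,7βH,8βH)-6β,15-epoxy-9α-hydroxyelema-1,3,11(13)-trien-12,8-olide | C=C[C@]1(C)[C@H](O)[C@@H]2OC(=O)C(=C)[C@@H]2[C@H]3OCC(=C)[C@@H]13 | intermediate
19 | (2Z)-2-methylbut-2-enoic acid (angelic acid) | OC(=O)/C(C)=C\C | starting material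
20 | (2Z)-2-methylbut-2-enoic 2,4,6-trichlorobenzoic anhydride | O=C(OC(=O)c1c(Cl)cc(Cl)cc1Cl)/C(C)=C\C | intermediate (not isolated)
21 | (5αH,7βH,8βH)-9α-[(2Z)-2-methylbut-2-enoyloxy]-6β,15-epoxyelema-1,3,11(13)-trien-12,8-olide | C=C[C@]1(C)[C@H](OC(=O)/C(C)=C\C)[C@@H]2OC(=O)C(=C)[C@@H]2[C@H]3OCC(=C)[C@@H]13 | intermediate
22 | (3aR,4S,5R,6S,7S,7aR)-4-(acetyloxy)-6-ethenyl-5-(3-iodoprop-1-en-2-yl)-6-methyl-3-methylidene-2-oxooctahydro-1-benzofuran-7-yl (2Z)-2-methylbut-2-enoate | C=C[C@]1(C)[C@H](OC(=O)/C(C)=C\C)[C@@H]2OC(=O)C(=C)[C@@H]2[C@@H](OC(C)=O)[C@H]1C(=C)CI | intermediate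
23 | (3aR,4S,5R,6S,7S,7aR)-4-(acetyloxy)-6-ethenyl-6-methyl-3-methylidene-2-oxo-5-(3-oxoprop-1-en-2-yl)octahydro-1-benzofuran-7-yl (2Z)-2-methylbut-2-enoate (CNP0252310.2) | C=C[C@]1(C)[C@H](OC(=O)/C(C)=C\C)[C@@H]2OC(=O)C(=C)[C@@H]2[C@@H](OC(C)=O)[C@H]1C(=C)C=O | target

**Totals and risks**

Total step count: 16. Longest linear sequence: 16 steps, from (S)-(+)-carvone 1 to 23.

The three steps most likely to fail:

Step 9 (the proposed new reaction). It can fail by β-hydride loss from the C-14 methyl to an exocyclic enone, by direct Stille coupling before cyclisation, or by giving the C-10 epimer. The fallback uses known chemistry and sets out from 11. A reductive Heck cyclisation (Pd(OAc)2, PPh3, HCO2Na, DMF, 80 °C) gives the cis-fused C-10-unsubstituted ketone F1 as a C-10 epimer mixture. Thermodynamic silylation (Me3SiCl, Et3N, DMF, 110 °C) gives the tetrasubstituted trimethylsilyl enol ether F2. MeLi releases the lithium enolate, which adds to (phenylselanyl)acetaldehyde at −78 °C on the face anti to the C-5 substituent to give the β-hydroxy selenide F3. Reductive elimination with SOCl2/Et3N forms the vinyl group, and the sequence comes back to the route at 13.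

Step 13 (facial selectivity at C-9). If hydride attacks from the α face, the 9β-alcohol results. The fallback sets out from 15 and changes the order of events. Enolate hydroxylation (LiN(SiMe3)2, then 3-phenyl-2-(phenylsulfonyl)oxaziridine) gives the 8β-hydroxy keto acid F4. Hydroxyl-directed reduction with Me4NBH(OAc)3 in MeCN/AcOH delivers hydride intramolecularly from the β face to give the 8β,9α-dihydroxy acid F5. Mitsunobu lactonisation (PPh3, diisopropyl azodicarboxylate, THF) closes the lactone at the less hindered C-8 with inversion, and the sequence comes back at 18.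

Step 15 (ether opening beside the angelate and α-methylene lactone). Iodide or traces of HI may isomerise the angelate or add to the lactone. The fallback sets out from 21. Acetolysis with Ac2O and catalytic Sc(OSO2CF3)3 in MeCN at −20 °C gives the 6β,15-diacetate F6. Immobilised Candida antarctica lipase B in pH 7 buffer/acetone removes only the primary allylic acetate to give the allylic alcohol F7. MnO2 in CH2Cl2 oxidises it to the enal, and the sequence comes back at 23.

**Further compounds**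

F1 | step 9 | (3aR,7R,7aR)-7-(3,3-dimethoxyprop-1-en-2-yl)-4-methyl-3-methylidenehexahydro-1-benzofuran-5(2H)-one (C-4 epimer mixture) | CC1C(=O)C[C@H](C(=C)C(OC)OC)[C@H]2OCC(=C)[C@@H]12
F2 | step 9 | trimethylsilyl enol ether of F1 (C-9 silyloxy, C-9=C-10 double bond) | CC1=C(O[Si](C)(C)C)C[C@H](C(=C)C(OC)OC)[C@H]2OCC(=C)[C@@H]12
F3 | step 9 | C-10 α-[1-hydroxy-2-(phenylselanyl)ethyl] ketone (13 with CH(OH)CH2SePh in place of vinyl; carbinol epimers) | OC(C[Se]c1ccccc1)[C@]1(C)C(=O)C[C@H](C(=C)C(OC)OC)[C@H]2OCC(=C)[C@@H]12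
F4 | step 13 | 2-[(3aS,4S,6S,7S,7aS)-4-ethenyl-6-hydroxy-4-methyl-3-methylidene-5-oxooctahydro-1-benzofuran-7-yl]prop-2-enoic acid (8β-hydroxy keto acid) | C=C[C@]1(C)C(=O)[C@@H](O)[C@H](C(=C)C(=O)O)[C@H]2OCC(=C)[C@@H]12
F5 | step 13 | 8β,9α-dihydroxy acid (F4 with the ketone reduced to the 9α-alcohol) | C=C[C@]1(C)[C@H](O)[C@@H](O)[C@H](C(=C)C(=O)O)[C@H]2OCC(=C)[C@@H]12
F6 | step 15 | 6β,15-diacetate (22 with OAc in place of I) | C=C[C@]1(C)[C@H](OC(=O)/C(C)=C\C)[C@@H]2OC(=O)C(=C)[C@@H]2[C@@H](OC(C)=O)[C@H]1C(=C)COC(C)=O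
F7 | step 15 | 15-alcohol (22 with OH in place of I) | C=C[C@]1(C)[C@H](OC(=O)/C(C)=C\C)[C@@H]2OC(=O)C(=C)[C@@H]2[C@@H](OC(C)=O)[C@H]1C(=C)CO
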